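**Retrosynthetic overview**
1. The target comes from its diol by acetylation, and the diol from a C2 ketone with a C15 benzyl ether by dissolving-metal reduction (equatorial C2 carbinol, benzyl ether removed in the same step).
2. Key disconnection: C1–C2 and C5–C10 together, back to a monocyclic 2-alkyl-3,3-dimethylcyclobutanone in which C2 and C5 are joined by a temporary bond that the target does not contain; rhodium-catalysed C–C activation and alkene insertion ("cut-and-sew") stitches the C10=C1 alkene into that bond.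
3. Enabling feature: in ring A the oxygen-bearing C2 sits between two CH2 groups and is 1,4-related to the ring-fusion CH (C5) through C3H2–C4Me2, and the C1–C10 edge ends at the methyl-bearing quaternary C10. So C2(=O)–C3–C4Me2–C5 is a 3,3-dimethylcyclobutanone once C2–C5 is closed, C10(Me)=C1H2 is a 1,1-disubstituted alkene, and the Z C7=C8 bond of ring B holds C6 and C9 cis in the four-carbon tether.
4. Precursor assembly: C5–C6 by SAMP-hydrazone alkylation of 3,3-dimethylcyclobutanone (sets C5) with a (Z)-allylic bromide; Z geometry by syn-methylcupration of an ynoate; C9 by Sharpless epoxidation and alkynylalane opening with inversion; C10=C1 by Corey–Winter olefination.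
5. (S)-Citronellol supplies C1, C9–C16, C20 and the C13 stereocentre. Ring order: the purchased cyclobutanone is carried as a temporary ring, then rings B (C5–C10) and A (C1–C2) close together in the key step.

Key step: step 12

Remark: atoms carry labdane numbers. Ring A is C1–C5 with C10, ring B is C5–C10. C2 bears the ring acetate, C4 the gem-dimethyl group, C10 the angular methyl (C20), C8 the vinylic methyl (C17), and C9 the side chain C11–C15 (C16 on C13). In this numbering the target is (2R,5R,9R,10R,13S).

**Route**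

Step 1
Reactants: 1 (S)-citronellol
Product: 2 (S)-citronellyl benzyl ether ({[(3S)-3,7-dimethyloct-6-en-1-yl]oxy}methyl)benzene
Conditions: NaH, BnBr, n-Bu4NI (cat.), THF, 0 °C → rt
Reagents that add atoms: benzyl bromide BrCc1ccccc1
Why: Williamson etherification of the primary alkoxide gives a benzyl ether that should tolerate every later step and is removed by the dissolving metal of step 13, the C13 stereocentre being untouched.

Step 2
Reactants: 2 (S)-citronellyl benzyl ether
Product: 3 (2E,6S)-8-(benzyloxy)-2,6-dimethyloct-2-en-1-ol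
Conditions: SeO2 (0.5 equiv), t-BuOOH (3 equiv), CH2Cl2, rt
Reagents that add atoms: tert-butyl hydroperoxide CC(C)(C)OO (oxygen, relayed by selenium dioxide O=[Se]=O)
Why: SeO2 allylic oxidation (ene reaction followed by 2,3-sigmatropic shift) is selective for the (E)-methyl group of a 2-methylalk-2-ene, so the E allylic alcohol oxygenated at C1 should result.

Step 3
Reactants: 3 (2E,6S)-8-(benzyloxy)-2,6-dimethyloct-2-en-1-ol
Product: 4 [(2R,3R)-3-[(3S)-5-(benzyloxy)-3-methylpentyl]-2-methyloxiran-2-yl]methanol
Conditions: Ti(OiPr)4 (10 mol %), D-(−)-diethyl tartrate (12 mol %), t-BuOOH, 4 Å molecular sieves, CH2Cl2, −20 °C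
Reagents that add atoms: tert-butyl hydroperoxide CC(C)(C)OO
Why: Sharpless asymmetric epoxidation, in which the D-(−)-tartrate complex of tetravalent titanium delivers oxygen to the face of an (E)-2-methyl allylic alcohol that gives the (2R,3R)-epoxide, fixes C9 (to be inverted in step 4) and C10 under catalyst control irrespective of the remote C13 centre.

Step 4
Reactants: 4 [(2R,3R)-3-[(3S)-5-(benzyloxy)-3-methylpentyl]-2-methyloxiran-2-yl]methanol
Product: 6 (2S,3R,6S)-8-(benzyloxy)-3-ethynyl-2,6-dimethyloctane-1,2-diol, via trimethylsilylethynyl diol 5 (not isolated)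
Conditions: Me3SiC≡CH, n-BuLi, toluene, −78 → 0 °C; Et2AlCl; then 4, 0 °C → rt; aq. KNaC4H4O6; then K2CO3, MeOH, rt
Reagents that add atoms: ethynyltrimethylsilane C#C[Si](C)(C)C
Why: alkoxide-directed opening of a 2,3-epoxy alcohol by a diethylalkynylalane is an SN2 attack at C3 (here C9, the only epoxide carbon that is not quaternary) with inversion, which attaches C8 and should set the C9 stereocentre of the target, after which K2CO3 in methanol removes the silyl group.

Step 5
Reactants: 6 (2S,3R,6S)-8-(benzyloxy)-3-ethynyl-2,6-dimethyloctane-1,2-diol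
Product: 8 ({[(3S,6S)-6-ethynyl-3,7-dimethyloct-7-en-1-yl]oxy}methyl)benzene, via cyclic thionocarbonate 7 (not isolated)
Conditions: 1,1′-thiocarbonyldiimidazole, DMAP (cat.), toluene, 100 °C; then P(OMe)3, 110 °C
Reagents that add atoms: 1,1′-thiocarbonyldiimidazole S=C(n1ccnc1)n1ccnc1 (its C=S is carried only in 7)
Why: Corey–Winter olefination, in which the cyclic thionocarbonate of the 1,2-diol undergoes phosphite-induced syn-cycloelimination, should convert C10(OH)–C1H2OH into the 1,1-disubstituted alkene C10=C1 without touching C9.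

Step 6
Reactants: 8 ({[(3S,6S)-6-ethynyl-3,7-dimethyloct-7-en-1-yl]oxy}methyl)benzene
Product: 10 methyl (4S,7S)-9-(benzyloxy)-7-methyl-4-(prop-1-en-2-yl)non-2-ynoate, via lithium acetylide 9 (not isolated)
Conditions: n-BuLi, THF, −78 °C; ClCO2Me, −78 → 0 °C
Reagents that add atoms: methyl chloroformate COC(=O)Cl
Why: the acetylenic C–H is by far the most acidic site, so lithiation and C-acylation of the acetylide with methyl chloroformate should give the ynoate and add C6.

Step 7
Reactants: 10 methyl (4S,7S)-9-(benzyloxy)-7-methyl-4-(prop-1-en-2-yl)non-2-ynoate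
Product: 11 methyl (2Z,4S,7S)-9-(benzyloxy)-3,7-dimethyl-4-(prop-1-en-2-yl)non-2-enoate
Conditions: Me2CuLi (from CuI and MeLi), THF, −78 °C; MeOH then aq. NH4Cl at −78 °C
Reagents that add atoms: lithium dimethylcuprate [Li+].C[Cu-]C
Why: conjugate addition of the Gilman reagent to an ynoate is a syn-carbocupration and low-temperature protonation occurs with retention, so the new methyl (C17) should end cis to H7 and C6 cis to C9, the Z geometry that ring B requires.

Step 8
Reactants: 11 methyl (2Z,4S,7S)-9-(benzyloxy)-3,7-dimethyl-4-(prop-1-en-2-yl)non-2-enoate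
Product: 12 (2Z,4S,7S)-9-(benzyloxy)-3,7-dimethyl-4-(prop-1-en-2-yl)non-2-en-1-ol
Conditions: i-Bu2AlH (2.5 equiv), CH2Cl2, −78 °C
Reagents that add atoms: none
Why: 1,2-reduction of the α,β-unsaturated ester by i-Bu2AlH should give the allylic alcohol with the double-bond geometry unchanged.

Step 9
Reactants: 12 (2Z,4S,7S)-9-(benzyloxy)-3,7-dimethyl-4-(prop-1-en-2-yl)non-2-en-1-ol
Product: 13 ({[(3S,6S,7Z)-9-bromo-3,7-dimethyl-6-(prop-1-en-2-yl)non-7-en-1-yl]oxy}methyl)benzene
Conditions: CBr4, PPh3, CH2Cl2, 0 °C
Reagents that add atoms: carbon tetrabromide BrC(Br)(Br)Br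
Why: the Appel reaction replaces the primary allylic hydroxyl by bromide through SN2 at C6 under neutral conditions, so neither allylic transposition nor Z/E isomerisation is expected.

Step 10
Reactants: 14 3,3-dimethylcyclobutan-1-one; 15 (S)-1-amino-2-(methoxymethyl)pyrrolidine (SAMP)
Product: 16 (2S)-N-(3,3-dimethylcyclobutylidene)-2-(methoxymethyl)pyrrolidin-1-amine
Conditions: cyclohexane, 4 Å molecular sieves, 60 °C
Reagents that add atoms: none
Why: condensation of the symmetric ketone with the chiral hydrazine gives a single hydrazone, free of C=N isomers, ready for Enders-type asymmetric alkylation.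

Step 11
Reactants: 16 (2S)-N-(3,3-dimethylcyclobutylidene)-2-(methoxymethyl)pyrrolidin-1-amine; 13 ({[(3S,6S,7Z)-9-bromo-3,7-dimethyl-6-(prop-1-en-2-yl)non-7-en-1-yl]oxy}methyl)benzene
Product: 19 (2R)-2-[(2Z,4S,7S)-9-(benzyloxy)-3,7-dimethyl-4-(prop-1-en-2-yl)non-2-en-1-yl]-3,3-dimethylcyclobutan-1-one, via lithium azaenolate 17 (not isolated), via alkylated hydrazone 18 (not isolated)
Conditions: LiN(i-Pr)2, THF, 0 °C; then 13, −100 °C → rt; then saturated aq. oxalic acid/Et2O, rt
Reagents that add atoms: water O
Why: Enders SAMP-hydrazone alkylation, in which the methoxy-chelated lithium azaenolate is attacked by the reactive allylic bromide on the face left open by the auxiliary, should set C5 as R (the sense known for SAMP hydrazones of cyclic ketones), and two-phase oxalic acid hydrolysis should release the ketone without epimerisation and without harm to the alkenes.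

Step 12
Reactants: 19 (2R)-2-[(2Z,4S,7S)-9-(benzyloxy)-3,7-dimethyl-4-(prop-1-en-2-yl)non-2-en-1-yl]-3,3-dimethylcyclobutan-1-one
Product: 20 (4aR,8R,8aR)-8-[(3S)-5-(benzyloxy)-3-methylpentyl]-4,4,7,8a-tetramethyl-3,4,4a,5,8,8a-hexahydronaphthalen-2(1H)-one
Conditions: [Rh(C2H4)2Cl]2 (5 mol %), DTBM-SEGPHOS (antipode matched to the 2R ketone, 12 mol %), AgSbF6 (12 mol %), 1,4-dioxane, 25 → 60 °C
Reagents that add atoms: none
Why: Proposed new method: cationic monovalent rhodium, guided by the tethered alkene, should add oxidatively to the strained acyl–C5 bond (C2–C5) of the cyclobutanone to give a rhodacyclopentanone of trivalent rhodium, the C10=C1 alkene then inserts into the Rh–C5 bond (C5 to C10, rhodium to C1) and acyl–alkyl reductive elimination joins C1 to C2, so that the two alkene carbons are stitched into the cleaved C2–C5 bond in a formal [4+2] process. The closest known reaction type is the rhodium-catalysed intramolecular carboacylation ("cut-and-sew") of cyclobutanones that carry a 1,1-disubstituted alkene on a three-atom tether at the α-carbon, which gives trans-fused bicyclic ketones with a quaternary fusion carbon under mild conditions; what is new here is the four-carbon all-carbon tether (a decalin instead of a hydrindane) and the gem-dimethyl group next to the migrating carbon. Ring B closes by 6-exo-trig migratory insertion and ring A by reductive elimination from the seven-membered acyl-rhodacycle. C5 keeps its configuration (retention in both oxidative addition and migration), and the new quaternary C10 is set by the alkene face, which C5 (through the trans-fused insertion geometry that places the C10 methyl anti to H5), the C9 side chain (pseudo-equatorial in the forming cyclohexene) and the matched ligand antipode should all direct to the same side. The step needs C2–C5 rather than C2–C3 cleavage (secured by alkene chelation, insertion into C2–C3 being reversible and unproductive), insertion of the 1,1-disubstituted alkene rather than the trisubstituted C7=C8 alkene (which could only close a four-membered ring), and no decarbonylation, β-hydride loss or migration of the skipped diene, which the low temperature of the cationic catalyst should secure, while the Z C7=C8 bond holds C6 and C9 cis and preorganises the closure.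

Step 13
Reactants: 20 (4aR,8R,8aR)-8-[(3S)-5-(benzyloxy)-3-methylpentyl]-4,4,7,8a-tetramethyl-3,4,4a,5,8,8a-hexahydronaphthalen-2(1H)-one
Product: 21 (2R,4aR,8R,8aR)-8-[(3S)-5-hydroxy-3-methylpentyl]-4,4,7,8a-tetramethyl-1,2,3,4,4a,5,8,8a-octahydronaphthalen-2-ol
Conditions: Li, NH3(l)/THF, EtOH (2 equiv), −78 → −33 °C; NH4Cl
Reagents that add atoms: none
Why: dissolving-metal reduction of the ketone is thermodynamically controlled and should give the equatorial (2R) alcohol, whereas hydride reagents would be steered by the axial methyls on C4 and C10 to the face that gives the axial epimer, and the same conditions cleave the benzyl ether while leaving the isolated trisubstituted alkene alone.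

Step 14
Reactants: 21 (2R,4aR,8R,8aR)-8-[(3S)-5-hydroxy-3-methylpentyl]-4,4,7,8a-tetramethyl-1,2,3,4,4a,5,8,8a-octahydronaphthalen-2-ol
Product: 22 CNP0220683.1, (2R,4aR,8R,8aR)-8-[(3S)-5-(acetyloxy)-3-methylpentyl]-4,4,7,8a-tetramethyl-1,2,3,4,4a,5,8,8a-octahydronaphthalen-2-yl acetate
Conditions: Ac2O, pyridine, DMAP (cat.), CH2Cl2, rt
Reagents that add atoms: acetic anhydride CC(=O)OC(C)=O
Why: DMAP-catalysed acylation should esterify the primary and the equatorial secondary hydroxyl to give the diacetate without touching any stereocentre.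

**Compound list**
1 | (S)-citronellol | OCC[C@@H](C)CCC=C(C)C | starting material
2 | (S)-citronellyl benzyl ether | c1ccccc1COCC[C@@H](C)CCC=C(C)C | intermediate
3 | (2E,6S)-8-(benzyloxy)-2,6-dimethyloct-2-en-1-ol | c1ccccc1COCC[C@@H](C)CC/C=C(\C)CO | intermediate
4 | [(2R,3R)-3-[(3S)-5-(benzyloxy)-3-methylpentyl]-2-methyloxiran-2-yl]methanol | c1ccccc1COCC[C@@H](C)CC[C@H]1O[C@]1(C)CO | intermediate
5 | (2S,3R,6S)-8-(benzyloxy)-2,6-dimethyl-3-[(trimethylsilyl)ethynyl]octane-1,2-diol (not isolated) | c1ccccc1COCC[C@@H](C)CC[C@H](C#C[Si](C)(C)C)[C@](C)(O)CO | intermediate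
6 | (2S,3R,6S)-8-(benzyloxy)-3-ethynyl-2,6-dimethyloctane-1,2-diol | c1ccccc1COCC[C@@H](C)CC[C@H](C#C)[C@](C)(O)CO | intermediate
7 | (4S)-4-[(3R,6S)-8-(benzyloxy)-6-methyloct-1-yn-3-yl]-4-methyl-1,3-dioxolane-2-thione (not isolated) | c1ccccc1COCC[C@@H](C)CC[C@H](C#C)[C@]1(C)OC(=S)OC1 | intermediate
8 | ({[(3S,6S)-6-ethynyl-3,7-dimethyloct-7-en-1-yl]oxy}methyl)benzene | c1ccccc1COCC[C@@H](C)CC[C@H](C#C)C(C)=C | intermediate
9 | lithium acetylide of 8 (not isolated) | c1ccccc1COCC[C@@H](C)CC[C@H](C#C[Li])C(C)=C | intermediate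
10 | methyl (4S,7S)-9-(benzyloxy)-7-methyl-4-(prop-1-en-2-yl)non-2-ynoate | c1ccccc1COCC[C@@H](C)CC[C@H](C#CC(=O)OC)C(C)=C | intermediate
11 | methyl (2Z,4S,7S)-9-(benzyloxy)-3,7-dimethyl-4-(prop-1-en-2-yl)non-2-enoate | c1ccccc1COCC[C@@H](C)CC[C@H](/C(C)=C\C(=O)OC)C(C)=C | intermediate
12 | (2Z,4S,7S)-9-(benzyloxy)-3,7-dimethyl-4-(prop-1-en-2-yl)non-2-en-1-ol | c1ccccc1COCC[C@@H](C)CC[C@H](/C(C)=C\CO)C(C)=C | intermediate
13 | ({[(3S,6S,7Z)-9-bromo-3,7-dimethyl-6-(prop-1-en-2-yl)non-7-en-1-yl]oxy}methyl)benzene | c1ccccc1COCC[C@@H](C)CC[C@H](/C(C)=C\CBr)C(C)=C | intermediate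
14 | 3,3-dimethylcyclobutan-1-one | CC1(C)CC(=O)C1 | starting material
15 | (S)-1-amino-2-(methoxymethyl)pyrrolidine (SAMP) | COC[C@@H]1CCCN1N | starting material
16 | (2S)-N-(3,3-dimethylcyclobutylidene)-2-(methoxymethyl)pyrrolidin-1-amine | COC[C@@H]1CCCN1N=C1CC(C)(C)C1 | intermediate
17 | lithium azaenolate of 16 (not isolated) | COC[C@@H]1CCCN1N([Li])C1=CC(C)(C)C1 | intermediate
18 | SAMP hydrazone of 19 (not isolated; C=N geometry not defined) | c1ccccc1COCC[C@@H](C)CC[C@H](/C(C)=C\C[C@@H]1C(C)(C)CC1=NN1CCC[C@H]1COC)C(C)=C | intermediate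
19 | (2R)-2-[(2Z,4S,7S)-9-(benzyloxy)-3,7-dimethyl-4-(prop-1-en-2-yl)non-2-en-1-yl]-3,3-dimethylcyclobutan-1-one | c1ccccc1COCC[C@@H](C)CC[C@H](/C(C)=C\C[C@@H]1C(C)(C)CC1=O)C(C)=C | intermediate
20 | (4aR,8R,8aR)-8-[(3S)-5-(benzyloxy)-3-methylpentyl]-4,4,7,8a-tetramethyl-3,4,4a,5,8,8a-hexahydronaphthalen-2(1H)-one | c1ccccc1COCC[C@@H](C)CC[C@@H]1C(C)=CC[C@@H]2C(C)(C)CC(=O)C[C@@]12C | intermediate
21 | (2R,4aR,8R,8aR)-8-[(3S)-5-hydroxy-3-methylpentyl]-4,4,7,8a-tetramethyl-1,2,3,4,4a,5,8,8a-octahydronaphthalen-2-ol | OCC[C@@H](C)CC[C@@H]1C(C)=CC[C@@H]2C(C)(C)C[C@@H](O)C[C@@]12C | intermediate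
22 | CNP0220683.1, (2R,4aR,8R,8aR)-8-[(3S)-5-(acetyloxy)-3-methylpentyl]-4,4,7,8a-tetramethyl-1,2,3,4,4a,5,8,8a-octahydronaphthalen-2-yl acetate | CC(=O)OCC[C@@H](C)CC[C@@H]1C(C)=CC[C@@H]2C(C)(C)C[C@@H](OC(C)=O)C[C@@]12C | target

**Summary**
Total step count: 14. Longest linear sequence: 13 steps (steps 1–9 and 11–14, from 1).

Steps most likely to fail:

1. Step 12 (Proposed new method). What may go wrong: rhodium may insert into C2–C3 or extrude CO, the rhodacycle may lose a β-hydrogen from C6, the skipped diene may isomerise, or the alkene may insert on the wrong face and give a cis ring fusion. Fallback with known chemistry, setting out from 13 and coming back at 20: the lithium dienolate of ethyl 3-methylbut-2-enoate (LiN(i-Pr)2, THF/DMPU, −78 °C) should be alkylated at its α-carbon by 13 to give the deconjugated ethyl ester F1, whose new centre (C5) later becomes sp2. LiOH should give the acid F2 and (COCl)2 with catalytic DMF the acid chloride F3. Et3N in refluxing toluene at high dilution should eliminate HCl to the vinylketene F4, which should undergo intramolecular ketene–alkene [2+2] cycloaddition (ketene carbonyl carbon C2 to the terminal C1, ketene α-carbon C5 to the more substituted C10), closing ring B and giving the cis-fused 2-isopropenylcyclobutanone F5 with C10 set relative to C9. Thermal 1,3-acyl shift of this 2-vinylcyclobutanone (toluene, sealed tube, about 180 °C) should expand the four-membered ring to the cyclohex-3-enone F6. DBU should move the double bond into conjugation and equilibrate C5 to the trans-fused enone F7. Conjugate methylation with Me2CuLi/Me3SiCl at C4 should complete the gem-dimethyl group and give 20.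

2. Step 4. What may go wrong: the alane may attack the tertiary epoxide carbon C10, or the Lewis acid may rearrange the epoxide instead of allowing SN2 at the hindered C9. Fallback, setting out from 3 and coming back at 8: ClP(O)(OEt)2/pyridine should give the (E)-allylic diethyl phosphate F8. A copper-catalysed, ligand-controlled SN2′ substitution with i-Bu2Al–C≡C–SiMe3 (CuCl2·2H2O and a chiral sulfonate-bearing imidazolinium salt as carbene precursor, antipode chosen for S at C9) should place the alkyne on C9 while the double bond shifts to C10=C1, giving the silylated enyne F9. K2CO3 in MeOH should then give 8, bypassing steps 3–5.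

3. Step 11. What may go wrong: slow alkylation of the hindered azaenolate (α-carbon next to CMe2), poor facial selectivity, or partial epimerisation of C5 during hydrazone cleavage. Fallback, setting out from 13 and 14 and coming back at 19: 14 and Me2NNH2 should give the achiral dimethylhydrazone F10. LiN(i-Pr)2 then 13 should give the alkylated dimethylhydrazone F11 as a pair of C5 epimers, and aqueous CuCl2 should hydrolyse it to 19 together with its (2S)-epimer F12. In step 12 the enantiopure bisphosphine–rhodium catalyst would then take 19 by kinetic resolution, and recovered F12 would be re-equilibrated at C5 with DBU and recycled.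

Further compounds
F1 | step 12 | ethyl 2-[(2Z,4S,7S)-9-(benzyloxy)-3,7-dimethyl-4-(prop-1-en-2-yl)non-2-en-1-yl]-3-methylbut-3-enoate (both C2 epimers) | c1ccccc1COCC[C@@H](C)CC[C@H](/C(C)=C\CC(C(C)=C)C(=O)OCC)C(C)=C
F2 | step 12 | 2-[(2Z,4S,7S)-9-(benzyloxy)-3,7-dimethyl-4-(prop-1-en-2-yl)non-2-en-1-yl]-3-methylbut-3-enoic acid | c1ccccc1COCC[C@@H](C)CC[C@H](/C(C)=C\CC(C(C)=C)C(=O)O)C(C)=C
F3 | step 12 | 2-[(2Z,4S,7S)-9-(benzyloxy)-3,7-dimethyl-4-(prop-1-en-2-yl)non-2-en-1-yl]-3-methylbut-3-enoyl chloride | c1ccccc1COCC[C@@H](C)CC[C@H](/C(C)=C\CC(C(C)=C)C(=O)Cl)C(C)=C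
F4 | step 12 | vinylketene from F3, (4Z,6S,9S)-11-(benzyloxy)-5,9-dimethyl-2,6-di(prop-1-en-2-yl)undeca-1,4-dien-1-one | c1ccccc1COCC[C@@H](C)CC[C@H](/C(C)=C\CC(=C=O)C(C)=C)C(C)=C
F5 | step 12 | cis-fused 2-[(3S)-5-(benzyloxy)-3-methylpentyl]-1,3-dimethyl-6-(prop-1-en-2-yl)bicyclo[4.2.0]oct-3-en-7-one (C9 and C10 as in 20) | c1ccccc1COCC[C@@H](C)CC[C@@H]1C(C)=CC[C@@]2(C(C)=C)C(=O)C[C@@]12C
F6 | step 12 | 8-[(3S)-5-(benzyloxy)-3-methylpentyl]-4,7,8a-trimethyl-1,5,8,8a-tetrahydronaphthalen-2(3H)-one (C9 and C10 as in 20) | c1ccccc1COCC[C@@H](C)CC[C@@H]1C(C)=CCC2=C(C)CC(=O)C[C@@]12C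
F7 | step 12 | trans-fused 8-[(3S)-5-(benzyloxy)-3-methylpentyl]-4,7,8a-trimethyl-4a,5,8,8a-tetrahydronaphthalen-2(1H)-one (C5, C9 and C10 as in 20) | c1ccccc1COCC[C@@H](C)CC[C@@H]1C(C)=CC[C@@H]2C(C)=CC(=O)C[C@@]12C
F8 | step 4 | (2E,6S)-8-(benzyloxy)-2,6-dimethyloct-2-en-1-yl diethyl phosphate | c1ccccc1COCC[C@@H](C)CC/C=C(\C)COP(=O)(OCC)OCC
F9 | step 4 | ({[(3S,6S)-3,7-dimethyl-6-[(trimethylsilyl)ethynyl]oct-7-en-1-yl]oxy}methyl)benzene | c1ccccc1COCC[C@@H](C)CC[C@H](C#C[Si](C)(C)C)C(C)=C
F10 | step 11 | 2-(3,3-dimethylcyclobutylidene)-1,1-dimethylhydrazine | CN(C)N=C1CC(C)(C)C1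
F11 | step 11 | N,N-dimethylhydrazone of 19 and of its C5 epimer (mixture) | c1ccccc1COCC[C@@H](C)CC[C@H](/C(C)=C\CC1C(C)(C)CC1=NN(C)C)C(C)=C
F12 | step 11 | (2S)-2-[(2Z,4S,7S)-9-(benzyloxy)-3,7-dimethyl-4-(prop-1-en-2-yl)non-2-en-1-yl]-3,3-dimethylcyclobutan-1-one | c1ccccc1COCC[C@@H](C)CC[C@H](/C(C)=C\C[C@H]1C(C)(C)CC1=O)C(C)=C
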